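**Plan**
- Retrosynthesis: after removal of the two silyl groups and saturation of C2=C3, ring B is cut at C2=C3 by ring-closing metathesis. This works because the C2–C3 bridge of ring B is unsubstituted and sits between the carbinol C1 and the diarylmethine C4, both benzylic on ring A, so each can be made as a vinyl-bearing allylic stereocentre on an ortho-disubstituted benzene.
- The diene is then cut at C4–C4a (iridium-catalysed allylic arylation) into the arylzinc of an (S)-1-(2-bromo-3-methoxyphenyl)allyl silyl ether and a 3-(naphthyl)allyl carbonate derived from naphthalene-1,8-diol.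
- Forward: naphthalene fragment (steps 1–6), ring A fragment (steps 7–9), C4–C4a coupling (step 10), closure of ring B (step 11), alkene reduction and desilylation (steps 12–13).
- Stereochemistry: C1 from a Sharpless kinetic resolution (step 8), C4 from the chiral iridium–phosphoramidite catalyst (step 10); ring closure, diimide reduction and deprotection leave both centres untouched and give the cis (1S,4S) tetralin.

Key step: step 11

Assumption: the sense of induction of the iridium–phosphoramidite catalyst in step 10 is assigned by analogy with simpler 3-arylallyl carbonates; if this substrate reacts on the other allyl face, the antipodal ligand is used and nothing else changes.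

**Route**

Step 1
Reactants: 1 naphthalene-1,8-diol
Product: 2 8-methoxynaphthalen-1-ol
Conditions: MeI (1.05 equiv), K2CO3 (1.1 equiv), acetone, reflux
Reagents that add atoms: iodomethane, CI
Why: Williamson ether synthesis; after the first O-methylation the remaining peri hydroxyl is hydrogen-bonded to the new methoxy oxygen and less acidic, so one equivalent of MeI should stop at the monoether.

Step 2
Reactants: 2 8-methoxynaphthalen-1-ol
Product: 3 4-bromo-8-methoxynaphthalen-1-ol
Conditions: NBS (1.0 equiv), MeCN, -20 °C to 0 °C, dark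
Reagents that add atoms: N-bromosuccinimide, O=C1CCC(=O)N1Br
Why: Electrophilic aromatic bromination; the free naphthol ring is far more activated than the anisole ring, and in a polar solvent without amine base NBS should attack the alpha position para to the hydroxyl (C4) in preference to the ortho position C2.

Step 3
Reactants: 3 4-bromo-8-methoxynaphthalen-1-ol
Product: 4 [(4-bromo-8-methoxynaphthalen-1-yl)oxy]tri(propan-2-yl)silane
Conditions: iPr3SiCl, imidazole, DMF, rt
Reagents that add atoms: chlorotri(propan-2-yl)silane, CC(C)[Si](Cl)(C(C)C)C(C)C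
Why: Silyl ether formation on the phenol; the bulky triisopropylsilyl group masks the acidic OH for the organometallic steps and should last until the final fluoride treatment.

Step 4
Reactants: 4 [(4-bromo-8-methoxynaphthalen-1-yl)oxy]tri(propan-2-yl)silane; 5 methyl acrylate
Product: 6 methyl (2E)-3-[5-methoxy-4-(triisopropylsilyloxy)naphthalen-1-yl]prop-2-enoate
Conditions: Pd(OAc)2 (5 mol%), P(o-tol)3 (10 mol%), Et3N, MeCN, 85 °C
Reagents that add atoms: none
Why: Heck reaction; oxidative addition of the aryl bromide to zerovalent palladium, syn insertion of the acrylate and syn beta-hydride elimination should give the (E)-cinnamate-type ester.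

Step 5
Reactants: 6 methyl (2E)-3-[5-methoxy-4-(triisopropylsilyloxy)naphthalen-1-yl]prop-2-enoate
Product: 7 (2E)-3-[5-methoxy-4-(triisopropylsilyloxy)naphthalen-1-yl]prop-2-en-1-ol
Conditions: iBu2AlH (2.2 equiv), CH2Cl2, -78 °C; aq. potassium sodium tartrate
Reagents that add atoms: none
Why: 1,2-Reduction of the conjugated ester by the aluminium hydride at low temperature should give the (E)-allylic alcohol without touching the alkene or the aryl silyl ether.

Step 6
Reactants: 7 (2E)-3-[5-methoxy-4-(triisopropylsilyloxy)naphthalen-1-yl]prop-2-en-1-ol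
Product: 8 methyl (2E)-3-[5-methoxy-4-(triisopropylsilyloxy)naphthalen-1-yl]prop-2-en-1-yl carbonate
Conditions: ClCO2Me, pyridine, CH2Cl2, 0 °C
Reagents that add atoms: methyl chloroformate, COC(=O)Cl
Why: O-Acylation of the primary alcohol gives the linear allylic methyl carbonate, the leaving group needed for oxidative addition to iridium in step 10.

Step 7
Reactants: 9 2-bromo-3-methoxybenzaldehyde; 10 vinylmagnesium bromide
Product: 11 rac-1-(2-bromo-3-methoxyphenyl)prop-2-en-1-ol
Conditions: CH2=CHMgBr (1.2 equiv), THF, -78 °C to 0 °C; aq. NH4Cl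
Reagents that add atoms: none
Why: Grignard 1,2-addition to the aldehyde; the aryl bromide does not exchange with the vinyl Grignard reagent at low temperature, and the carbinol is formed as the racemate.

Step 8
Reactants: 11 rac-1-(2-bromo-3-methoxyphenyl)prop-2-en-1-ol
Product: 12 (1S)-1-(2-bromo-3-methoxyphenyl)prop-2-en-1-ol
Conditions: Ti(OiPr)4, L-(+)-diisopropyl tartrate, t-BuOOH (0.6 equiv), 4 Å molecular sieves, CH2Cl2, -20 °C
Reagents that add atoms: none
Why: Sharpless kinetic resolution; with the (2R,3R)-tartrate the titanium peroxo complex should epoxidise the (R)-carbinol much faster than the (S)-carbinol, so stopping slightly beyond half conversion should leave the (S)-alcohol, which becomes C1 of the target.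

Step 9
Reactants: 12 (1S)-1-(2-bromo-3-methoxyphenyl)prop-2-en-1-ol
Product: 13 tert-butyl{[(1S)-1-(2-bromo-3-methoxyphenyl)prop-2-en-1-yl]oxy}dimethylsilane
Conditions: t-BuMe2SiCl, imidazole, DMF, rt
Reagents that add atoms: tert-butylchlorodimethylsilane, CC(C)(C)[Si](C)(C)Cl
Why: Silyl ether formation on the secondary alcohol; the C1 stereocentre is not involved, and the silyl ether later disfavours ionisation of the allylic and benzylic C1–O bond.

Step 10
Reactants: 13 tert-butyl{[(1S)-1-(2-bromo-3-methoxyphenyl)prop-2-en-1-yl]oxy}dimethylsilane (1.5 equiv); 8 methyl (2E)-3-[5-methoxy-4-(triisopropylsilyloxy)naphthalen-1-yl]prop-2-en-1-yl carbonate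
Product: 16 tert-butyl{[(1S)-1-(3-methoxy-2-{(1S)-1-[5-methoxy-4-(triisopropylsilyloxy)naphthalen-1-yl]prop-2-en-1-yl}phenyl)prop-2-en-1-yl]oxy}dimethylsilane, via aryllithium 14 (not isolated), via arylzinc bromide 15 (not isolated)
Conditions: n-BuLi, THF, -78 °C; ZnBr2, -78 °C to rt; then 8, [Ir(cod)Cl]2 (2 mol%), O,O'-[(S)-1,1'-binaphthalene-2,2'-diyl] N,N-bis[(S)-1-(2-methoxyphenyl)ethyl]phosphoramidite (4 mol%), THF, rt
Reagents that add atoms: none
Why: Bromine–lithium exchange and immediate transmetalation give an arylzinc that tolerates the carbonate, and iridium-catalysed asymmetric allylic arylation (oxidative addition of the carbonate to monovalent iridium, then aryl transfer to the substituted allyl terminus) should form the C4–C4a bond at the naphthyl-bearing carbon; the ligand is chosen so that the aryl group enters on the Si face of that carbon (priorities naphthyl > C2 > H), which gives (S) at C4 under catalyst control, independent of the remote (S)-C1 centre.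

Step 11
Reactants: 16 tert-butyl{[(1S)-1-(3-methoxy-2-{(1S)-1-[5-methoxy-4-(triisopropylsilyloxy)naphthalen-1-yl]prop-2-en-1-yl}phenyl)prop-2-en-1-yl]oxy}dimethylsilane
Product: 17 tert-butyl({(1S,4S)-5-methoxy-4-[5-methoxy-4-(triisopropylsilyloxy)naphthalen-1-yl]-1,4-dihydronaphthalen-1-yl}oxy)dimethylsilane (cis)
Conditions: second-generation Grubbs catalyst RuCl2(H2IMes)(PCy3)(=CHPh) (5 mol%), 1,4-benzoquinone (10 mol%), CH2Cl2 (0.005 M), 40 °C
Reagents that add atoms: none
Why: Ring-closing alkene metathesis by the Chauvin mechanism: the ruthenium benzylidene exchanges onto one terminal vinyl group, the new alkylidene undergoes (2+2) cycloaddition with the second vinyl group, and cycloreversion of the ruthenacyclobutane releases ethene and the C2=C3 bond. The closest known reaction type is the metathesis of 1,2-bis(allyl)benzenes carrying an allylic oxygen substituent to 1,4-dihydronaphthalenes. Ring B closes as a six-membered carbocycle by alkene–alkene metathesis of the 1,7-diene, with the ortho-phenylene unit of ring A holding the two vinyl groups within reach and forcing the new alkene to be cis in the ring. No stereocentre is created, and C1 and C4 are carried through unchanged because neither C–H bond takes part in the carbene chemistry. The step needs chemoselectivity for ring closure over oligomerisation, over ruthenium hydride-induced migration of the alkene towards the doubly benzylic C4–H, and over loss of silanol with aromatisation. High dilution, the benzoquinone hydride scavenger, the bulk and poor leaving-group ability of the silyl ether and neutral aprotic conditions are expected to secure this.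

Step 12
Reactants: 17 tert-butyl({(1S,4S)-5-methoxy-4-[5-methoxy-4-(triisopropylsilyloxy)naphthalen-1-yl]-1,4-dihydronaphthalen-1-yl}oxy)dimethylsilane
Product: 18 tert-butyl({(1S,4S)-5-methoxy-4-[5-methoxy-4-(triisopropylsilyloxy)naphthalen-1-yl]-1,2,3,4-tetrahydronaphthalen-1-yl}oxy)dimethylsilane
Conditions: 2-nitrobenzenesulfonyl hydrazide (excess), Et3N, CH2Cl2, rt
Reagents that add atoms: none
Why: Diimide reduction; concerted syn transfer of two hydrogens from diazene generated in the flask should saturate the cis-disubstituted C2=C3 alkene without a metal, so neither benzylic C–O hydrogenolysis, alkene migration nor epimerisation at C1 or C4 is expected.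

Step 13
Reactants: 18 tert-butyl({(1S,4S)-5-methoxy-4-[5-methoxy-4-(triisopropylsilyloxy)naphthalen-1-yl]-1,2,3,4-tetrahydronaphthalen-1-yl}oxy)dimethylsilane
Product: 19 (1S,4S)-4-(4-hydroxy-5-methoxynaphthalen-1-yl)-5-methoxy-1,2,3,4-tetrahydronaphthalen-1-ol
Conditions: Bu4NF (3 equiv), AcOH (3 equiv), THF, 0 °C to rt, under argon
Reagents that add atoms: none
Why: Fluoride-induced desilylation should cleave both Si–O bonds (aryl triisopropylsilyl ether and secondary tert-butyldimethylsilyl ether) under buffered conditions that neither ionise the benzylic C1–O bond nor expose the electron-rich naphtholate to air, leaving both stereocentres untouched.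

**Compound list**

1 | naphthalene-1,8-diol | Oc1cccc2cccc(O)c12 | starting material
2 | 8-methoxynaphthalen-1-ol | COc1cccc2cccc(O)c12 | intermediate
3 | 4-bromo-8-methoxynaphthalen-1-ol | COc1cccc2c(Br)ccc(O)c12 | intermediate
4 | [(4-bromo-8-methoxynaphthalen-1-yl)oxy]tri(propan-2-yl)silane | COc1cccc2c(Br)ccc(O[Si](C(C)C)(C(C)C)C(C)C)c12 | intermediate
5 | methyl acrylate | C=CC(=O)OC | starting material
6 | methyl (2E)-3-[5-methoxy-4-(triisopropylsilyloxy)naphthalen-1-yl]prop-2-enoate | COC(=O)/C=C/c1ccc(O[Si](C(C)C)(C(C)C)C(C)C)c2c(OC)cccc12 | intermediate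
7 | (2E)-3-[5-methoxy-4-(triisopropylsilyloxy)naphthalen-1-yl]prop-2-en-1-ol | OC/C=C/c1ccc(O[Si](C(C)C)(C(C)C)C(C)C)c2c(OC)cccc12 | intermediate
8 | methyl (2E)-3-[5-methoxy-4-(triisopropylsilyloxy)naphthalen-1-yl]prop-2-en-1-yl carbonate | COC(=O)OC/C=C/c1ccc(O[Si](C(C)C)(C(C)C)C(C)C)c2c(OC)cccc12 | intermediate
9 | 2-bromo-3-methoxybenzaldehyde | COc1cccc(C=O)c1Br | starting material
10 | vinylmagnesium bromide | C=C[Mg]Br | starting material
11 | rac-1-(2-bromo-3-methoxyphenyl)prop-2-en-1-ol | COc1cccc(C(O)C=C)c1Br | intermediate
12 | (1S)-1-(2-bromo-3-methoxyphenyl)prop-2-en-1-ol | COc1cccc([C@@H](O)C=C)c1Br | intermediate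
13 | tert-butyl{[(1S)-1-(2-bromo-3-methoxyphenyl)prop-2-en-1-yl]oxy}dimethylsilane | COc1cccc([C@@H](O[Si](C)(C)C(C)(C)C)C=C)c1Br | intermediate
14 | {2-[(1S)-1-(tert-butyldimethylsilyloxy)prop-2-en-1-yl]-6-methoxyphenyl}lithium | COc1cccc([C@@H](O[Si](C)(C)C(C)(C)C)C=C)c1[Li] | intermediate
15 | bromo{2-[(1S)-1-(tert-butyldimethylsilyloxy)prop-2-en-1-yl]-6-methoxyphenyl}zinc | COc1cccc([C@@H](O[Si](C)(C)C(C)(C)C)C=C)c1[Zn]Br | intermediate
16 | tert-butyl{[(1S)-1-(3-methoxy-2-{(1S)-1-[5-methoxy-4-(triisopropylsilyloxy)naphthalen-1-yl]prop-2-en-1-yl}phenyl)prop-2-en-1-yl]oxy}dimethylsilane | COc1cccc([C@@H](O[Si](C)(C)C(C)(C)C)C=C)c1[C@H](c1ccc(O[Si](C(C)C)(C(C)C)C(C)C)c2c(OC)cccc12)C=C | intermediate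
17 | tert-butyl({(1S,4S)-5-methoxy-4-[5-methoxy-4-(triisopropylsilyloxy)naphthalen-1-yl]-1,4-dihydronaphthalen-1-yl}oxy)dimethylsilane | COc1cccc2c1[C@H](c1ccc(O[Si](C(C)C)(C(C)C)C(C)C)c3c(OC)cccc13)C=C[C@@H]2O[Si](C)(C)C(C)(C)C | intermediate
18 | tert-butyl({(1S,4S)-5-methoxy-4-[5-methoxy-4-(triisopropylsilyloxy)naphthalen-1-yl]-1,2,3,4-tetrahydronaphthalen-1-yl}oxy)dimethylsilane | COc1cccc2c1[C@H](c1ccc(O[Si](C(C)C)(C(C)C)C(C)C)c3c(OC)cccc13)CC[C@@H]2O[Si](C)(C)C(C)(C)C | intermediate
19 | (1S,4S)-4-(4-hydroxy-5-methoxynaphthalen-1-yl)-5-methoxy-1,2,3,4-tetrahydronaphthalen-1-ol | COc1cccc2c1[C@H](c1ccc(O)c3c(OC)cccc13)CC[C@@H]2O | target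

**Step count**

Total: 13 steps. Longest linear sequence: 10 steps (steps 1–6, then 10–13).

**Steps most likely to fail and fallbacks**

1. Step 10.
   - What may go wrong: transfer of the ortho,ortho'-disubstituted aryl group from zinc to the allyliridium complex may be slow, may go to the unsubstituted allyl terminus (linear isomer), or may proceed with eroded facial selectivity. Silyl migration from oxygen to the lithiated carbon before transmetalation is a further hazard.
   - Fallback: C4 is set first with a small ortho group on the nucleophile, and C1 is built afterwards.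
   - Aldehyde 9 is converted with I2 and aqueous NH3 in THF into 2-bromo-3-methoxybenzonitrile F1.
   - Bromine–magnesium exchange with iPrMgCl·LiCl gives (2-cyano-6-methoxyphenyl)magnesium chloride F2, and ZnBr2 then gives (2-cyano-6-methoxyphenyl)zinc bromide F3.
   - F3 is coupled with carbonate 8 under the same iridium–phosphoramidite catalysis to give 3-methoxy-2-{(1S)-1-[5-methoxy-4-(triisopropylsilyloxy)naphthalen-1-yl]prop-2-en-1-yl}benzonitrile F4.
   - Reduction with iBu2AlH and mild acidic hydrolysis of the imine gives 3-methoxy-2-{(1S)-1-[5-methoxy-4-(triisopropylsilyloxy)naphthalen-1-yl]prop-2-en-1-yl}benzaldehyde F5.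
   - Addition of CH2=CHMgBr gives 1-(3-methoxy-2-{(1S)-1-[5-methoxy-4-(triisopropylsilyloxy)naphthalen-1-yl]prop-2-en-1-yl}phenyl)prop-2-en-1-ol F6 as a mixture of C1 epimers.
   - Sharpless kinetic resolution with Ti(OiPr)4, L-(+)-diisopropyl tartrate and t-BuOOH consumes the (1R) epimer and leaves (1S)-1-(3-methoxy-2-{(1S)-1-[5-methoxy-4-(triisopropylsilyloxy)naphthalen-1-yl]prop-2-en-1-yl}phenyl)prop-2-en-1-ol F7.
   - Silylation with t-BuMe2SiCl and imidazole returns to the route at diene 16.

2. Step 11.
   - What may go wrong: slow turnover at the two branched allylic vinyl groups would give ruthenium hydride species time to move the new alkene out of the C2=C3 position; loss of silanol and aromatisation to the 1-arylnaphthalene would follow, in the flask or on purification.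
   - Fallback: ring closure and saturation are merged so that the labile dihydronaphthalene is never isolated. Diene 16 is cyclised with the same ruthenium carbene; once closure is complete the vessel is put under H2 pressure, which converts the carbene into a ruthenium hydride hydrogenation catalyst that reduces the fresh C2=C3 bond in the same pot (tandem metathesis–hydrogenation). The route is rejoined at tetralin 18 and no new compound is made.

3. Step 2.
   - What may go wrong: competing attack at C2 (ortho to the hydroxyl), overbromination, or attack on the methoxy-bearing ring would give regioisomer mixtures.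
   - Fallback: the regiochemical question is removed by symmetry.
   - Diol 1 is exhaustively methylated (Me2SO4, K2CO3, acetone) to 1,8-dimethoxynaphthalene F8.
   - Vilsmeier–Haack formylation (POCl3, DMF) gives 4,5-dimethoxynaphthalene-1-carbaldehyde F9.
   - Nucleophilic demethylation with NaSEt in DMF should cleave only the methoxy group para to the formyl group, whose aryloxide is the better leaving group, giving 4-hydroxy-5-methoxynaphthalene-1-carbaldehyde F10.
   - Silylation with iPr3SiCl and imidazole gives 5-methoxy-4-(triisopropylsilyloxy)naphthalene-1-carbaldehyde F11.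
   - Horner–Wadsworth–Emmons olefination with trimethyl phosphonoacetate and NaH returns to the route at ester 6.

**Further compounds**

F1 | step 10 | 2-bromo-3-methoxybenzonitrile | COc1cccc(C#N)c1Br
F2 | step 10 | (2-cyano-6-methoxyphenyl)magnesium chloride | COc1cccc(C#N)c1[Mg]Cl
F3 | step 10 | (2-cyano-6-methoxyphenyl)zinc bromide | COc1cccc(C#N)c1[Zn]Br
F4 | step 10 | 3-methoxy-2-{(1S)-1-[5-methoxy-4-(triisopropylsilyloxy)naphthalen-1-yl]prop-2-en-1-yl}benzonitrile | COc1cccc(C#N)c1[C@H](c1ccc(O[Si](C(C)C)(C(C)C)C(C)C)c2c(OC)cccc12)C=C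
F5 | step 10 | 3-methoxy-2-{(1S)-1-[5-methoxy-4-(triisopropylsilyloxy)naphthalen-1-yl]prop-2-en-1-yl}benzaldehyde | COc1cccc(C=O)c1[C@H](c1ccc(O[Si](C(C)C)(C(C)C)C(C)C)c2c(OC)cccc12)C=C
F6 | step 10 | 1-(3-methoxy-2-{(1S)-1-[5-methoxy-4-(triisopropylsilyloxy)naphthalen-1-yl]prop-2-en-1-yl}phenyl)prop-2-en-1-ol (C1 epimers) | COc1cccc(C(O)C=C)c1[C@H](c1ccc(O[Si](C(C)C)(C(C)C)C(C)C)c2c(OC)cccc12)C=C
F7 | step 10 | (1S)-1-(3-methoxy-2-{(1S)-1-[5-methoxy-4-(triisopropylsilyloxy)naphthalen-1-yl]prop-2-en-1-yl}phenyl)prop-2-en-1-ol | COc1cccc([C@@H](O)C=C)c1[C@H](c1ccc(O[Si](C(C)C)(C(C)C)C(C)C)c2c(OC)cccc12)C=C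
F0 | step 11 | none | none
F8 | step 2 | 1,8-dimethoxynaphthalene | COc1cccc2cccc(OC)c12
F9 | step 2 | 4,5-dimethoxynaphthalene-1-carbaldehyde | COc1cccc2c(C=O)ccc(OC)c12
F10 | step 2 | 4-hydroxy-5-methoxynaphthalene-1-carbaldehyde | COc1cccc2c(C=O)ccc(O)c12
F11 | step 2 | 5-methoxy-4-(triisopropylsilyloxy)naphthalene-1-carbaldehyde | COc1cccc2c(C=O)ccc(O[Si](C(C)C)(C(C)C)C(C)C)c12
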